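**Retrosynthetic overview**
1. The C1 ketone comes from a late oxidation of a silyl-protected C1 carbinol. The side-chain oxirane comes from Shi epoxidation of a prenyl group, which comes from cross-metathesis of an allyl carbinol. The C2' carbinol comes from catalytic asymmetric allylation of a ring-bound 2-substituted acrolein, made from an isopropenyl group by ene chlorination and N-oxide oxidation.
2. The ring oxirane comes from vanadium-catalysed hydroxyl-directed epoxidation. The directing cis C4 carbinol comes from a ketoreductase reduction of a C4 enone unmasked from a dimethyl ketal.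
3. The C6 oxygen comes from enolate hydroxylation trans to the C5 substituent. C5, the first stereocentre, comes from a Rh/BINAP-catalysed 1,4-addition of an isopropenyl borate to an achiral quinone monoketal made from 4-methoxy-2-methylphenol.
4. Ring order: the carbocycle is present from the start (dearomatised phenol), then the ring oxirane (step 9), last the side-chain oxirane (step 16).

Assumption and numbering: a member of a commercial ketoreductase panel is taken to accept the C4 enone of step 8 and give the 4,5-cis alcohol; ring locants follow the target's cyclohexanone (C1 = C=O, C2 = C–CH3, C4 = C–O-tigloyl, C5 = side-chain carbon, C6 = C–OAc), side-chain carbons are primed (C1' on the ring, C2' carbinol, C4' oxirane CH).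

**Route**

Step 1
Reactants: 1 4-methoxy-2-methylphenol
Product: 2 4,4-dimethoxy-2-methylcyclohexa-2,5-dien-1-one
Conditions: PhI(OAc)2 (1.1 equiv), MeOH, 0 °C
Reagents that add atoms: methanol, CO
Why: Oxidative dearomatisation of a p-methoxyphenol with methanol trapping at C4 (hypervalent-iodine phenol oxidation) gives the achiral quinone monoketal that already carries the C2 methyl and the oxygen of the future C4 carbinol.

Step 2
Reactants: 2 4,4-dimethoxy-2-methylcyclohexa-2,5-dien-1-one; 3 potassium trifluoro(prop-1-en-2-yl)borate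
Product: 4 (5R)-4,4-dimethoxy-2-methyl-5-(prop-1-en-2-yl)cyclohex-2-en-1-one
Conditions: [Rh(cod)Cl]2 (2.5 mol %), (R)-BINAP (6 mol %), Et3N (2 equiv), toluene/H2O (10:1), 30 °C
Reagents that add atoms: potassium trifluoro(prop-1-en-2-yl)borate 3, [K+].C=C(C)[B-](F)(F)F
Why: Hayashi–Miyaura rhodium-catalysed asymmetric 1,4-addition, in which the alkenylrhodium–BINAP species adds only to the unsubstituted C5=C6 enone (the 2-methyl enone is too hindered) and the ligand sets C5 as R, the first stereocentre (sense assigned by the Hayashi quadrant model; the antipodal ligand would give ent-4).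

Step 3
Reactants: 4 (5R)-4,4-dimethoxy-2-methyl-5-(prop-1-en-2-yl)cyclohex-2-en-1-one
Product: 6 6-hydroxy-4,4-dimethoxy-2-methyl-5-(prop-1-en-2-yl)cyclohex-2-en-1-one (6-OH trans to 5-isopropenyl), via potassium dienolate 5 (not isolated)
Conditions: KN(SiMe3)2 (1.1 equiv), THF, −78 °C; then 3-phenyl-2-(phenylsulfonyl)oxaziridine (1.3 equiv), −78 °C; AcOH quench
Reagents that add atoms: 3-phenyl-2-(phenylsulfonyl)oxaziridine, O=S(=O)(c1ccccc1)N1OC1c1ccccc1
Why: Deprotonation is possible only at C6 (C4 is quaternary) and the Davis oxaziridine oxidises the dienolate on the face anti to the adjacent C5 isopropenyl group, giving the 5,6-trans α-hydroxy ketone, which is also the thermodynamic isomer (Davis enolate hydroxylation).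

Step 4
Reactants: 6 6-hydroxy-4,4-dimethoxy-2-methyl-5-(prop-1-en-2-yl)cyclohex-2-en-1-one; 7 acetic anhydride
Product: 8 6-acetoxy-4,4-dimethoxy-2-methyl-5-(prop-1-en-2-yl)cyclohex-2-en-1-one (5,6-trans)
Conditions: Ac2O (1.5 equiv), pyridine, DMAP (5 mol %), CH2Cl2, 0 °C
Reagents that add atoms: acetic anhydride 7, CC(=O)OC(C)=O
Why: DMAP-catalysed acetylation installs the C6 acetate of the target on the only hydroxyl present, under conditions that do not epimerise the trans α-acyloxy ketone.

Step 5
Reactants: 8 6-acetoxy-4,4-dimethoxy-2-methyl-5-(prop-1-en-2-yl)cyclohex-2-en-1-one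
Product: 9 6-acetoxy-4,4-dimethoxy-2-methyl-5-(prop-1-en-2-yl)cyclohex-2-en-1-ol (1-OH trans to 6-OAc)
Conditions: NaBH4, CeCl3·7H2O, MeOH, −78 °C
Reagents that add atoms: none
Why: Luche 1,2-reduction removes the C1 carbonyl so that the C4 ketone can later be unmasked without forming an aromatisation-prone enedione; axial hydride delivery gives mainly the 1,6-trans alcohol, and the C1 configuration is erased again at step 18.

Step 6
Reactants: 9 6-acetoxy-4,4-dimethoxy-2-methyl-5-(prop-1-en-2-yl)cyclohex-2-en-1-ol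
Product: 10 1-O-tert-butyldimethylsilyl ether of 9
Conditions: TBSOTf (1.2 equiv), 2,6-lutidine (2 equiv), CH2Cl2, −78 °C
Reagents that add atoms: tert-butyldimethylsilyl triflate, CC(C)(C)[Si](C)(C)OS(=O)(=O)C(F)(F)F
Why: Low-temperature silylation of the allylic alcohol is faster than acetyl migration and gives an ether that survives to the penultimate step (any premature loss of the allylic ketal only anticipates step 7).

Step 7
Reactants: 10 1-O-tert-butyldimethylsilyl ether of 9
Product: 11 6-acetoxy-1-(tert-butyldimethylsilyloxy)-2-methyl-5-(prop-1-en-2-yl)cyclohex-2-en-4-one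
Conditions: PPTS (10 mol %), acetone/H2O (10:1), 23 °C
Reagents that add atoms: water, O
Why: The allylic dimethyl ketal ionises readily under mild acid and hydrolyses to the transposed enone while the silyl ether, acetate and isopropenyl group are untouched; C5 remains in its favoured trans relationship to C6 (acetal hydrolysis).

Step 8
Reactants: 11 6-acetoxy-1-(tert-butyldimethylsilyloxy)-2-methyl-5-(prop-1-en-2-yl)cyclohex-2-en-4-one
Product: 12 6-acetoxy-1-(tert-butyldimethylsilyloxy)-2-methyl-5-(prop-1-en-2-yl)cyclohex-2-en-4-ol (4-OH cis to 5-isopropenyl)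
Conditions: ketoreductase (NADPH-dependent alcohol dehydrogenase, panel hit for the 4,5-cis alcohol), NADP+ (1 mol %), i-PrOH (10 vol %), DMSO (10 vol %), KH2PO4/K2HPO4 buffer (0.1 M, pH 6.8), MgSO4 (2 mM), 30 °C
Reagents that add atoms: none
Why: The ketoreductase transfers hydride from NADPH to the face of the C4 carbonyl opposite the C5 isopropenyl group under enzyme control, giving the contra-steric cis 4,5-alcohol at near-neutral pH without reducing the alkene, cleaving the acetate or eliminating the β-acetoxy group (biocatalytic asymmetric ketone reduction).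

Step 9
Reactants: 12 6-acetoxy-1-(tert-butyldimethylsilyloxy)-2-methyl-5-(prop-1-en-2-yl)cyclohex-2-en-4-ol
Product: 13 2,3-epoxide of 12 (oxirane cis to 4-OH)
Conditions: VO(acac)2 (5 mol %), t-BuOOH (1.5 equiv, decane solution), CH2Cl2, 0 to 23 °C
Reagents that add atoms: tert-butyl hydroperoxide, CC(C)(C)OO
Why: Vanadium-catalysed hydroxyl-directed epoxidation delivers oxygen syn to the pseudoaxial C4 hydroxyl and sets C2 and C3 with the oxirane cis to the C4 oxygen, while the merely homoallylic isopropenyl alkene reacts far more slowly (Sharpless–Michaelson epoxidation).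

Step 10
Reactants: 13 2,3-epoxide of 12; 14 (E)-2-methylbut-2-enoyl chloride (tigloyl chloride)
Product: 15 4-O-tiglate of 13
Conditions: 14 (2 equiv), pyridine, DMAP (20 mol %), CH2Cl2, 0 to 35 °C
Reagents that add atoms: tigloyl chloride 14, C/C=C(\C)C(Cl)=O
Why: DMAP-catalysed acylation of the only free hydroxyl gives the ring tiglate, and the E geometry (the stable one) is retained.

Step 11
Reactants: 15 4-O-tiglate of 13
Product: 16 5-(3-chloroprop-1-en-2-yl) analogue of 15
Conditions: Ca(OCl)2, solid CO2, CH2Cl2/H2O, 0 °C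
Reagents that add atoms: calcium hypochlorite (chlorine delivered as HOCl), [Ca+2].[O-]Cl.[O-]Cl
Why: Ene-type chlorination with HOCl converts the isopropenyl group into a 2-(chloromethyl)vinyl group, as it does with carvone, while the electron-poor tiglate alkene and the oxirane are inert.

Step 12
Reactants: 16 5-(3-chloroprop-1-en-2-yl) analogue of 15
Product: 18 5-(3-oxoprop-1-en-2-yl) analogue of 15 (2-substituted acrolein), via alkoxyammonium chloride 17 (not isolated)
Conditions: N-methylmorpholine N-oxide (5 equiv), NaHCO3 (2 equiv), 4 Å MS, MeCN, 45 °C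
Reagents that add atoms: N-methylmorpholine N-oxide, C[N+]1([O-])CCOCC1
Why: SN2 O-alkylation of the amine oxide by the allylic chloride followed by base-induced loss of N-methylmorpholine gives the enal under nearly neutral conditions (Ganem-type N-oxide oxidation).

Step 13
Reactants: 18 5-(3-oxoprop-1-en-2-yl) analogue of 15; 19 allyltributylstannane
Product: 21 5-[(3S)-3-hydroxyhexa-1,5-dien-2-yl] analogue of 15, via tributylstannyl ether 20 (not isolated)
Conditions: Ti(OiPr)4 (10 mol %), (S)-BINOL (20 mol %), 4 Å MS, 19 (1.5 equiv), CH2Cl2, −20 °C; then aq. KF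
Reagents that add atoms: allyltributylstannane 19, C=CC[Sn](CCCC)(CCCC)CCCC
Why: In the Keck catalytic asymmetric allylation the (S)-BINOL–titanium Lewis acid activates only the aldehyde and directs allyl transfer to one face, setting C2' as S under catalyst control.

Step 14
Reactants: 21 5-[(3S)-3-hydroxyhexa-1,5-dien-2-yl] analogue of 15; 22 2-methylbut-2-ene
Product: 23 5-[(3S)-3-hydroxy-6-methylhepta-1,5-dien-2-yl] analogue of 15
Conditions: 22 (20 equiv), second-generation Grubbs catalyst (H2IMes)(PCy3)Cl2Ru=CHPh (5 mol %), CH2Cl2, 40 °C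
Reagents that add atoms: 2-methylbut-2-ene 22, CC=C(C)C
Why: Olefin cross-metathesis of the monosubstituted terminal alkene with excess 2-methylbut-2-ene gives the prenyl group, the 1,1-disubstituted and tiglate alkenes being unreactive, and running it before C2' acylation avoids ring-closing metathesis onto a C2' tiglate.

Step 15
Reactants: 23 5-[(3S)-3-hydroxy-6-methylhepta-1,5-dien-2-yl] analogue of 15; 14 (E)-2-methylbut-2-enoyl chloride
Product: 24 3'-O-tiglate of 23 (bis-tiglate)
Conditions: 14 (2 equiv), pyridine, DMAP (20 mol %), CH2Cl2, 0 to 23 °C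
Reagents that add atoms: tigloyl chloride 14, C/C=C(\C)C(Cl)=O
Why: DMAP-catalysed acylation of the allylic C2' hydroxyl, the only free hydroxyl, installs the second tiglate with retention at C2'.

Step 16
Reactants: 24 3'-O-tiglate of 23
Product: 25 1-O-tert-butyldimethylsilyl-protected C1 carbinol of the target [(4'R)-4',5'-epoxide of 24]
Conditions: D-fructose-derived Shi ketone (1,2:4,5-di-O-isopropylidene-β-D-erythro-2,3-hexodiulo-2,6-pyranose, 30 mol %), KHSO5 (as 2KHSO5·KHSO4·K2SO4, 1.4 equiv), K2CO3, Bu4NHSO4 (cat.), MeCN/CH2(OMe)2/aq. Na2B4O7–Na2EDTA buffer (pH 10.5), 0 °C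
Reagents that add atoms: potassium peroxymonosulfate, [K+].[O-]S(=O)(=O)OO
Why: In the Shi asymmetric epoxidation the chiral dioxirane attacks the electron-rich trisubstituted prenyl alkene much faster than the 1,1-disubstituted or tiglate alkenes and sets C4' as R under catalyst control.

Step 17
Reactants: 25 1-O-tert-butyldimethylsilyl-protected C1 carbinol of the target
Product: 26 C1 carbinol of the target (1-OH trans to 6-OAc)
Conditions: Bu4NF/AcOH (1:1, 3 equiv), THF, 0 to 23 °C
Reagents that add atoms: none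
Why: Acetic-acid-buffered fluoride cleaves the Si–O bond without opening the acid-sensitive 2,2-dimethyloxirane and keeps the medium non-basic, so the C6 acetate does not migrate to the liberated C1 hydroxyl (fluoride desilylation).

Step 18
Reactants: 26 C1 carbinol of the target
Product: 27 target CNP0407453.3
Conditions: Dess–Martin periodinane (1.5 equiv), NaHCO3, CH2Cl2, 0 to 23 °C
Reagents that add atoms: none
Why: Buffered Dess–Martin oxidation converts the secondary epoxy alcohol into the epoxy ketone without epimerising C6 or touching the oxiranes and esters, which completes the target.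

**Compound list**
1 | 4-methoxy-2-methylphenol | COc1ccc(O)c(C)c1 | starting material
2 | 4,4-dimethoxy-2-methylcyclohexa-2,5-dien-1-one | COC1(OC)C=CC(=O)C(C)=C1 | intermediate
3 | potassium trifluoro(prop-1-en-2-yl)borate | [K+].C=C(C)[B-](F)(F)F | starting material
4 | (5R)-4,4-dimethoxy-2-methyl-5-(prop-1-en-2-yl)cyclohex-2-en-1-one | C=C(C)[C@@H]1C(OC)(OC)C=C(C)C(=O)C1 | intermediate
5 | potassium C1/C6 dienolate of 4 | C=C(C)[C@@H]1C(OC)(OC)C=C(C)C([O-])=C1.[K+] | intermediate (not isolated)
6 | 6-hydroxy-4,4-dimethoxy-2-methyl-5-(prop-1-en-2-yl)cyclohex-2-en-1-one, 6-OH trans to 5-isopropenyl | C=C(C)[C@@H]1C(OC)(OC)C=C(C)C(=O)[C@H]1O | intermediate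
7 | acetic anhydride | CC(=O)OC(C)=O | starting material
8 | 6-acetoxy-4,4-dimethoxy-2-methyl-5-(prop-1-en-2-yl)cyclohex-2-en-1-one, 5,6-trans | C=C(C)[C@@H]1C(OC)(OC)C=C(C)C(=O)[C@H]1OC(C)=O | intermediate
9 | 6-acetoxy-4,4-dimethoxy-2-methyl-5-(prop-1-en-2-yl)cyclohex-2-en-1-ol, 1-OH trans to 6-OAc | C=C(C)[C@@H]1C(OC)(OC)C=C(C)[C@H](O)[C@H]1OC(C)=O | intermediate
10 | 1-O-tert-butyldimethylsilyl ether of 9 | C=C(C)[C@@H]1C(OC)(OC)C=C(C)[C@H](O[Si](C)(C)C(C)(C)C)[C@H]1OC(C)=O | intermediate
11 | 6-acetoxy-1-(tert-butyldimethylsilyloxy)-2-methyl-5-(prop-1-en-2-yl)cyclohex-2-en-4-one | C=C(C)[C@@H]1C(=O)C=C(C)[C@H](O[Si](C)(C)C(C)(C)C)[C@H]1OC(C)=O | intermediate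
12 | 6-acetoxy-1-(tert-butyldimethylsilyloxy)-2-methyl-5-(prop-1-en-2-yl)cyclohex-2-en-4-ol, 4-OH cis to 5-isopropenyl | C=C(C)[C@@H]1[C@H](O)C=C(C)[C@H](O[Si](C)(C)C(C)(C)C)[C@H]1OC(C)=O | intermediate
13 | 2,3-epoxide of 12, oxirane cis to 4-OH | C=C(C)[C@@H]1[C@H](O)[C@@H]2O[C@]2(C)[C@H](O[Si](C)(C)C(C)(C)C)[C@H]1OC(C)=O | intermediate
14 | (E)-2-methylbut-2-enoyl chloride (tigloyl chloride) | C/C=C(\C)C(Cl)=O | starting material
15 | 4-O-tiglate of 13 | C=C(C)[C@@H]1[C@H](OC(=O)/C(C)=C/C)[C@@H]2O[C@]2(C)[C@H](O[Si](C)(C)C(C)(C)C)[C@H]1OC(C)=O | intermediate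
16 | 5-(3-chloroprop-1-en-2-yl) analogue of 15 | C=C(CCl)[C@@H]1[C@H](OC(=O)/C(C)=C/C)[C@@H]2O[C@]2(C)[C@H](O[Si](C)(C)C(C)(C)C)[C@H]1OC(C)=O | intermediate
17 | N-allyloxy-N-methylmorpholinium chloride derived from 16 | C=C(CO[N+]1(C)CCOCC1)[C@@H]1[C@H](OC(=O)/C(C)=C/C)[C@@H]2O[C@]2(C)[C@H](O[Si](C)(C)C(C)(C)C)[C@H]1OC(C)=O.[Cl-] | intermediate (not isolated)
18 | 5-(3-oxoprop-1-en-2-yl) analogue of 15 | C=C(C=O)[C@@H]1[C@H](OC(=O)/C(C)=C/C)[C@@H]2O[C@]2(C)[C@H](O[Si](C)(C)C(C)(C)C)[C@H]1OC(C)=O | intermediate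
19 | allyltributylstannane | C=CC[Sn](CCCC)(CCCC)CCCC | starting material
20 | tributylstannyl ether of 21 | C=C([C@@H]1[C@H](OC(=O)/C(C)=C/C)[C@@H]2O[C@]2(C)[C@H](O[Si](C)(C)C(C)(C)C)[C@H]1OC(C)=O)[C@H](CC=C)O[Sn](CCCC)(CCCC)CCCC | intermediate (not isolated)
21 | 5-[(3S)-3-hydroxyhexa-1,5-dien-2-yl] analogue of 15 | C=C([C@@H]1[C@H](OC(=O)/C(C)=C/C)[C@@H]2O[C@]2(C)[C@H](O[Si](C)(C)C(C)(C)C)[C@H]1OC(C)=O)[C@H](CC=C)O | intermediate
22 | 2-methylbut-2-ene | CC=C(C)C | starting material
23 | 5-[(3S)-3-hydroxy-6-methylhepta-1,5-dien-2-yl] analogue of 15 | C=C([C@@H]1[C@H](OC(=O)/C(C)=C/C)[C@@H]2O[C@]2(C)[C@H](O[Si](C)(C)C(C)(C)C)[C@H]1OC(C)=O)[C@H](CC=C(C)C)O | intermediate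
24 | 3'-O-tiglate of 23 (bis-tiglate) | C=C([C@@H]1[C@H](OC(=O)/C(C)=C/C)[C@@H]2O[C@]2(C)[C@H](O[Si](C)(C)C(C)(C)C)[C@H]1OC(C)=O)[C@H](CC=C(C)C)OC(=O)/C(C)=C/C | intermediate
25 | 1-O-tert-butyldimethylsilyl-protected C1 carbinol of the target, (4'R)-oxirane | C=C([C@@H]1[C@H](OC(=O)/C(C)=C/C)[C@@H]2O[C@]2(C)[C@H](O[Si](C)(C)C(C)(C)C)[C@H]1OC(C)=O)[C@H](C[C@H]1OC1(C)C)OC(=O)/C(C)=C/C | intermediate
26 | C1 carbinol of the target, 1-OH trans to 6-OAc | C=C([C@@H]1[C@H](OC(=O)/C(C)=C/C)[C@@H]2O[C@]2(C)[C@H](O)[C@H]1OC(C)=O)[C@H](C[C@H]1OC1(C)C)OC(=O)/C(C)=C/C | intermediate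
27 | CNP0407453.3: (2S,3S,4S,5R,6S)-6-acetoxy-2,3-epoxy-2-methyl-4-(tigloyloxy)-5-[(3S)-4-[(2R)-3,3-dimethyloxiran-2-yl]-3-(tigloyloxy)but-1-en-2-yl]cyclohexan-1-one | C=C([C@@H]1[C@H](OC(=O)/C(C)=C/C)[C@@H]2O[C@]2(C)C(=O)[C@H]1OC(C)=O)[C@H](C[C@H]1OC1(C)C)OC(=O)/C(C)=C/C | target

**Totals**
Total step count: 18. Longest linear sequence: 18 steps (from 1; all other starting materials enter as single reagents).

**Three steps most likely to fail**

Step 8 (ketoreductase reduction). The bulky silylated enone may be a poor substrate, or the available enzymes may favour the trans alcohol. The fallback sets out from 11 and comes back at 12. It replaces biocatalytic control by substrate control: LiBH(s-Bu)3 in THF at −78 °C reduces the β-methyl-substituted enone in 1,2-fashion, and the bulky hydride approaches equatorially, anti to the C5 isopropenyl group, so the axial 4,5-cis alcohol 12 forms directly. No new compound is made on this path (none F0).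

Step 12 (N-oxide oxidation of the allylic chloride). O-alkylation of the amine oxide by a hindered allylic chloride may be slow, and the amine set free can add to the acrolein. The fallback sets out from 16 and comes back at 18. It adjusts the oxidation level in separate stages: HCO2Cs in DMF at 40 °C displaces chloride to give the allylic formate F1. KHCO3 in MeOH at 0 °C then removes the formyl group far faster than the acetate or tiglate is touched, giving the allylic alcohol F2. MnO2 in CH2Cl2 oxidises the allylic alcohol to the enal 18.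

Step 17 (late desilylation). The hindered C1 silyl ether may resist buffered fluoride, and stronger conditions threaten the side-chain oxirane or promote acetyl migration. The fallback sets out from 24 and comes back at 27. It moves the deprotection in front of the side-chain epoxidation: HF·pyridine with extra pyridine in THF, tolerated because the acid-labile 2,2-dimethyloxirane is not yet present, gives the C1 alcohol F3. Dess–Martin periodinane with NaHCO3 gives the epoxy ketone F4. The Shi epoxidation of step 16, run briefly at 0 °C, is then the last step and gives 27 directly.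

**Further compounds**
F0 | step 8 | none | none
F1 | step 12 | 5-[3-(formyloxy)prop-1-en-2-yl] analogue of 15 (allylic formate) | C=C(COC=O)[C@@H]1[C@H](OC(=O)/C(C)=C/C)[C@@H]2O[C@]2(C)[C@H](O[Si](C)(C)C(C)(C)C)[C@H]1OC(C)=O
F2 | step 12 | 5-(3-hydroxyprop-1-en-2-yl) analogue of 15 (allylic alcohol) | C=C(CO)[C@@H]1[C@H](OC(=O)/C(C)=C/C)[C@@H]2O[C@]2(C)[C@H](O[Si](C)(C)C(C)(C)C)[C@H]1OC(C)=O
F3 | step 17 | C1 alcohol obtained by desilylation of 24 (prenyl alkene intact) | C=C([C@@H]1[C@H](OC(=O)/C(C)=C/C)[C@@H]2O[C@]2(C)[C@H](O)[C@H]1OC(C)=O)[C@H](CC=C(C)C)OC(=O)/C(C)=C/C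
F4 | step 17 | 4',5'-deoxy analogue of the target (C1 ketone with prenyl alkene) | C=C([C@@H]1[C@H](OC(=O)/C(C)=C/C)[C@@H]2O[C@]2(C)C(=O)[C@H]1OC(C)=O)[C@H](CC=C(C)C)OC(=O)/C(C)=C/C
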